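Of the substrate charged to the winter run, 92.2% is left after 4.00 h, so that flask stops short of 10 h, and the noon run, followed as far as 10.0 h, has to speak for it.

| setting | winter | noon | flask |
|---|---|---|---|
| substrate | 0.43 M | 0.29 M | 0.43 M |
| gas | 200 mM (held) | 200 mM (held) | 200 mM (held) |
| free catalyst | 2.2 mM | 2.2 mM | 2.2 mM |
| remark | the very flask that is asked about, followed so far | run made earlier |  |
| time |  |  | 10 h |

| run | time / h | target / % | substrate / % |
|---|---|---|---|
| winter | 0.500 | 0.7 | 100.3 |
| winter | 1.00 | 1.6 | 99.1 |
| winter | 1.50 | 1.1 | 98.3 |
| winter | 2.50 | 3.0 | 97.1 |
| winter | 3.00 | 4.5 | 95.1 |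
| winter | 4.00 | 6.2 | 92.2 |
| noon | 0.833 | 0.9 | 98.9 |
| noon | 1.33 | 1.8 | 97.4 |
| noon | 2.00 | 4.6 | 95.1 |
| noon | 3.00 | 5.7 | 94.3 |
| noon | 4.00 | 9.1 | 90.3 |
| noon | 6.00 | 13.3 | 85.1 |
| noon | 10.0 | 22.2 | 74.1 |

(scatter of a reading: 0.5 percentage points)

- at the start none of reagent is dissolved
- what was read earlier has a scatter of 0.5 percentage points, one standard deviation
- what may be going on: substrate + catalyst intermediate A -> catalyst intermediate B; gas <-> reagent; substrate -> decomposition product; reagent + free catalyst -> catalyst intermediate A; target <-> isomer of the product; catalyst intermediate C -> free catalyst + target; catalyst intermediate B -> catalyst intermediate C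

* concentration of target at 10 h, in M
* concentration of substrate at 10 h, in M

Read as concentrations, the target columns agree at their last shared time. The winter run holds 0.0267 M target at 4.00 h and the noon run 0.0264 M at the same time, although the winter charge of substrate is 1.48 times the noon charge. Target formation therefore looks zero-order in substrate.

Down the noon columns, target per hour is 0.00660 M/h at 4.00 h. The last noon reading gives 0.00644 M/h, the target rate, meaning the concentration of target formed per hour, while substrate falls to 0.215 M.

A constant rate integrates to target = rate × time, so the winter flask should hold 0.0644 M target at 10 h. The noon balance lacks 0.0107 M at its end. Taking the same amount off as well leaves 0.355 M substrate in the winter flask.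

The forecast differs slightly, with 0.065 M target and 0.352 M substrate. Its ground is “Winter has more substrate, so it should stay zero order”.

The winter flask gives 0.0661 M target and 0.356 M substrate, so the forecast held.

    substrate + catalyst intermediate A → catalyst intermediate B (k = 0.0160 /M/s)
    gas ⇌ reagent, rate k2*(csat - [reagent]) (kL = 1.10 × 10⁻⁵ /s)
    substrate → decomposition product (k = 4.20 × 10⁻⁸ /s)
    reagent + free catalyst → catalyst intermediate A (k = 0.420 /M/s)
    target ⇌ isomer of the product (K = 0.330, k = 8.30 × 10⁻⁶ /s)
    catalyst intermediate C → free catalyst + target (k = 0.0250 /s)
    catalyst intermediate B → catalyst intermediate C (k = 0.00670 /s)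

The target rate reckoned 0.0644 M for the winter flask against the 0.0661 M it gives. In that flask decomposition product stands at 0.139% of the substrate charged at 10.0 h; the half-life of substrate by that step alone, 190 d, is far longer than the time 10 h, and the step leaves target unchanged. Left until 15 h with the same charges, the flask should hold 0.0966 M target by the same reckoning, and it holds 0.0975 M. Unbound substrate still stands there at 74% of the charge.

(The numbers in the tables stem from a simulated flask for substances that don't exist; scatter was added.)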